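**Retrosynthetic overview**

1. Target 31 ⇐ 30 by acid hydrolysis of a pivalaldehyde acetal template; 30 ⇐ 29 by a DMAP O→C acyl shift that releases the 3-acyl-4-hydroxypyranone from its neutral enol ester.
2. 29 ⇐ 5-chloro-1,3-dioxan-4-one 10 + E-vinyl iodide 27 by a stereoconvergent Ni-catalysed electroreductive cross-coupling that forms the bond between the acid α-carbon and the alkene CH.
3. Enabling feature: target C2 is α to the carboxyl carbon C1 and β to the hydroxyl-bearing C3, so O–C3–C2–C1(=O)–O closes with pivalaldehyde to a six-membered 1,3-dioxan-4-one (O1, C2′, O3, C4, C5, C6). Ring C5 (= target C2) is then an α-halo ester/radical site beside the sec-butyl-bearing C6, and its partner is an sp2 CH of an E-1,2-disubstituted alkene, available as an E-vinyl iodide.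
4. 10 ⇐ (S)-2-methylbutanoic acid (C4 from the pool, C3 by Ru–BINAP hydrogenation); 27 ⇐ (R)-citronellal (methyl centre; alkyne → E-vinyl iodide; isopropylidene → CO2H) + pyranone 16 ⇐ ethyl (R)-3-hydroxybutanoate.
5. Ring order: dioxanone template (step 4), dihydropyranone (step 7), fragment coupling (step 13); the template ring is opened in the last step.

Key step: step 13

Remark: 10 is taken on as a mixture of C5 epimers, since step 13 passes through a planar C5 radical; 16 and its derivatives are written as enol tautomers, as in the target SMILES.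

**Left fragment (steps 1–5)**

Step 1
Reactants: 1 (S)-2-methylbutanoic acid; 2 potassium ethyl malonate
Product: 4 ethyl (4S)-4-methyl-3-oxohexanoate, via acyl imidazolide 3 (not isolated)
Conditions: CDI, THF, rt; then 2, MgCl2, Et3N, MeCN, rt → 40 °C; 1 M HCl
Reagents that add atoms: none
Why: Masamune–Brooks homologation, in which the acyl imidazolide acylates the magnesium enolate of the malonate half-ester and the adduct decarboxylates on acidic work-up; the near-neutral conditions should leave the α-stereocentre of 1 intact.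

Step 2
Reactants: 4 ethyl (4S)-4-methyl-3-oxohexanoate
Product: 5 ethyl (3S,4S)-3-hydroxy-4-methylhexanoate
Conditions: RuCl2[(R)-BINAP] (0.5 mol %), H2 (10 bar), EtOH, 50 °C
Reagents that add atoms: none
Why: Noyori asymmetric hydrogenation of a β-keto ester; the (R)-BINAP catalyst should deliver hydrogen with the facial sense that gives (R)-3-hydroxybutanoates, which is 3S here by CIP, under catalyst control and without touching C4.

Step 3
Reactants: 5 ethyl (3S,4S)-3-hydroxy-4-methylhexanoate
Product: 6 (3S,4S)-3-hydroxy-4-methylhexanoic acid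
Conditions: LiOH, THF/H2O, 0 °C → rt; then 1 M HCl to pH 2
Reagents that add atoms: lithium hydroxide, [Li+].[OH-]
Why: Saponification of an unhindered ethyl ester; neither stereocentre is enolisable under these conditions.

Step 4
Reactants: 6 (3S,4S)-3-hydroxy-4-methylhexanoic acid; 7 pivalaldehyde
Product: 8 (2R,6S)-2-tert-butyl-6-[(2S)-butan-2-yl]-1,3-dioxan-4-one (cis-2,6)
Conditions: TsOH·H2O (cat.), CH2Cl2, reflux, Dean–Stark
Reagents that add atoms: none
Why: Seebach-type acetalisation of a β-hydroxy acid; under acid-catalysed equilibration the acetal carbon should settle cis to C6 with tert-butyl and sec-butyl both equatorial, which fixes the 2R centre of the template.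

Step 5
Reactants: 8 (2R,6S)-2-tert-butyl-6-[(2S)-butan-2-yl]-1,3-dioxan-4-one
Product: 10 (2R,5RS,6R)-2-tert-butyl-6-[(2S)-butan-2-yl]-5-chloro-1,3-dioxan-4-one (C5 epimer mixture), via lithium enolate 9 (not isolated)
Conditions: LDA (1.1 equiv), THF, −78 °C; NCS (1.2 equiv), −78 °C; sat. NH4Cl at −78 °C
Reagents that add atoms: N-chlorosuccinimide, O=C1CCC(=O)N1Cl
Why: α-Chlorination of a lactone lithium enolate by an electrophilic chlorine source, held at −78 °C to avoid β-elimination of the enolate; attack trans to the C6 group is expected to dominate, but either epimer serves because step 13 erases this centre.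

**Pyranone (steps 6–7)**

Step 6
Reactants: 11 ethyl (R)-3-hydroxybutanoate; 12 tert-butyl acetate
Product: 14 tert-butyl (5R)-5-hydroxy-3-oxohexanoate, via lithium ester enolate 13 (not isolated)
Conditions: LDA (3.5 equiv), 12 (3.5 equiv), THF, −78 °C; then 11, −78 → −30 °C; aq. HCl
Reagents that add atoms: none
Why: Crossed Claisen condensation of excess lithium tert-butyl acetate enolate with the ethyl ester (the first equivalent is consumed by the hydroxyl); the carbinol centre is not involved.

Step 7
Reactants: 14 tert-butyl (5R)-5-hydroxy-3-oxohexanoate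
Product: 16 (6R)-4-hydroxy-6-methyl-5,6-dihydro-2H-pyran-2-one, via β-keto acid 15 (not isolated)
Conditions: TFA, CH2Cl2, rt
Reagents that add atoms: none
Why: Acidolysis of the tert-butyl ester followed by lactonisation of the δ-hydroxy β-keto acid gives the dihydropyranone as its conjugated enol; the stereocentre is untouched.

**Side chain and enol ester (steps 8–12)**

Step 8
Reactants: 17 (R)-citronellal; 18 dimethyl (1-diazo-2-oxopropyl)phosphonate
Product: 20 (4R)-4,8-dimethylnon-7-en-1-yne, via diazomethylphosphonate 19 (not isolated)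
Conditions: K2CO3, MeOH, 0 °C → rt
Reagents that add atoms: none
Why: Seyferth–Gilbert homologation in the Ohira–Bestmann version (methanolysis of 18, addition to the aldehyde, carbene 1,2-shift); the stereocentre is β to the aldehyde and cannot epimerise.

Step 9
Reactants: 20 (4R)-4,8-dimethylnon-7-en-1-yne
Product: 22 (1E,4R)-1-iodo-4,8-dimethylnona-1,7-diene, via alkenylzirconocene chloride 21 (not isolated)
Conditions: Cp2Zr(H)Cl (1.2 equiv), THF, rt; then I2, 0 °C
Reagents that add atoms: iodine, II
Why: Schwartz hydrozirconation adds Zr–H syn to the terminal alkyne with Zr at the terminus and leaves the trisubstituted alkene alone; iodinolysis with retention should give only the E-vinyl iodide.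

Step 10
Reactants: 22 (1E,4R)-1-iodo-4,8-dimethylnona-1,7-diene
Product: 24 (4R,6E)-7-iodo-4-methylhept-6-enal, via vicinal diol 23 (not isolated)
Conditions: OsO4 (2 mol %), NaIO4 (4 equiv), 2,6-lutidine, dioxane/H2O, rt
Reagents that add atoms: osmium tetroxide, O=[Os](=O)(=O)=O; sodium periodate, [Na+].[O-]I(=O)(=O)=O
Why: Lemieux–Johnson cleavage; OsO4 should dihydroxylate the electron-rich trisubstituted alkene in preference to the electron-poor iodoalkene, and periodate cleaves the diol.

Step 11
Reactants: 24 (4R,6E)-7-iodo-4-methylhept-6-enal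
Product: 25 (4R,6E)-7-iodo-4-methylhept-6-enoic acid
Conditions: NaClO2, NaH2PO4, 2-methyl-2-butene, t-BuOH/H2O, rt
Reagents that add atoms: sodium chlorite, [Na+].[O-]Cl=O
Why: Pinnick oxidation with a hypochlorite scavenger; the vinyl iodide and the remote stereocentre are inert.

Step 12
Reactants: 25 (4R,6E)-7-iodo-4-methylhept-6-enoic acid; 16 (6R)-4-hydroxy-6-methyl-5,6-dihydro-2H-pyran-2-one
Product: 27 (2R)-2-methyl-6-oxo-3,6-dihydro-2H-pyran-4-yl (4R,6E)-7-iodo-4-methylhept-6-enoate (4-O-acyl enol ester of 16), via acid chloride 26 (not isolated)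
Conditions: (COCl)2, DMF (cat.), CH2Cl2, 0 °C → rt, evaporate; then 16, Et3N, CH2Cl2, 0 °C
Reagents that add atoms: none
Why: Kinetic O-acylation of the enol of 16 by an acyl chloride without an acyl-transfer catalyst stops at the enol ester, which stores the acidic, chelating tricarbonyl in a neutral form for the coupling.

**Coupling and endgame (steps 13–15)**

Step 13
Reactants: 10 (2R,5RS,6R)-2-tert-butyl-6-[(2S)-butan-2-yl]-5-chloro-1,3-dioxan-4-one (C5 epimer mixture); 27 enol ester vinyl iodide
Product: 29 (2R,5R,6R)-2-tert-butyl-6-[(2S)-butan-2-yl]-5-[(1E,4R)-4-methyl-7-{[(2R)-2-methyl-6-oxo-3,6-dihydro-2H-pyran-4-yl]oxy}-7-oxohept-1-en-1-yl]-1,3-dioxan-4-one, via C5 radical 28 (not isolated)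
Conditions: NiBr2·dme (10 mol %), 2,2′-bipyridine (12 mol %), Bu4NBr, DMF, rt, undivided cell, Mg anode/Ni-foam cathode, constant current (ca. 2.5 F/mol of 27); 10 (1.5 equiv) added by syringe pump
Reagents that add atoms: none
Why: Cathodically formed (bpy)Ni(0) inserts into the C–I bond of 27 with retention, the reduced alkenyl–Ni species abstracts chlorine from either C5 epimer of 10 to give the planar α-carbonyl radical 28, and radical capture at nickel followed by reductive elimination forms the C5–C(sp2) bond. The closest known reaction type is the Ni-catalysed electroreductive cross-coupling of α-chloro esters with vinyl halides at a sacrificial anode; no ring is closed. The new stereocentre C5 is controlled by the template: the equatorial tert-butyl (C2) and sec-butyl (C6) groups lock the ring, so the nickel-bound alkenyl group should enter trans to the C6 substituent and give the 5R (5,6-trans) product, which is the 2,3-anti acid after ring opening; both epimers of 10 converge through 28. Cross- over homo-coupling is secured by the different activation modes of the two halides (two-electron insertion at C(sp2)–I, halogen abstraction at the activated C(sp3)–Cl) and by slow addition of 10, and the E geometry is kept because the alkenyl carbon never becomes a free radical. The ring holds the C6–O1 bond out of syn-coplanarity with any C5–Ni bond, which should suppress β-alkoxide elimination, and no acidic proton is present because the pyranone is carried as its enol ester.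

Step 14
Reactants: 29 coupled enol ester
Product: 30 (2R,5R,6R)-2-tert-butyl-6-[(2S)-butan-2-yl]-5-[(1E,4R)-7-[(6R)-4-hydroxy-6-methyl-2-oxo-5,6-dihydro-2H-pyran-3-yl]-4-methyl-7-oxohept-1-en-1-yl]-1,3-dioxan-4-one
Conditions: DMAP (1.2 equiv), toluene, rt → 40 °C; 1 M HCl wash
Reagents that add atoms: none
Why: DMAP-mediated O→C acyl migration (Fries-type rearrangement of an enol ester through an N-acylpyridinium/pyranone-enolate ion pair) should funnel the material to the chelated 3-acyl-4-hydroxypyranone; DMAP is too weak a base to epimerise C5 or move the alkene.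

Step 15
Reactants: 30 acylpyranone dioxanone
Product: 31 (2R,3R,4S)-3-hydroxy-2-[(1E,4R)-7-[(6R)-4-hydroxy-6-methyl-2-oxo-5,6-dihydro-2H-pyran-3-yl]-4-methyl-7-oxohept-1-en-1-yl]-4-methylhexanoic acid (target)
Conditions: 2 M HCl/THF (1:2), rt → 40 °C
Reagents that add atoms: water, O
Why: Acid hydrolysis of the acylal (α-alkoxyalkyl ester) template by ionisation and capture by water releases pivalaldehyde, the C3 hydroxyl and the C1 acid; no base is present, so C2 should not epimerise and the alkene should not move into conjugation.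

**Compound list**

1 | (S)-2-methylbutanoic acid | CC[C@H](C)C(=O)O | starting material
2 | potassium ethyl malonate | [K+].[O-]C(=O)CC(=O)OCC | starting material
3 | (2S)-1-(imidazol-1-yl)-2-methylbutan-1-one | CC[C@H](C)C(=O)n1ccnc1 | intermediate (not isolated)
4 | ethyl (4S)-4-methyl-3-oxohexanoate | CC[C@H](C)C(=O)CC(=O)OCC | intermediate
5 | ethyl (3S,4S)-3-hydroxy-4-methylhexanoate | CC[C@H](C)[C@@H](O)CC(=O)OCC | intermediate
6 | (3S,4S)-3-hydroxy-4-methylhexanoic acid | CC[C@H](C)[C@@H](O)CC(=O)O | intermediate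
7 | pivalaldehyde | CC(C)(C)C=O | starting material
8 | (2R,6S)-2-tert-butyl-6-[(2S)-butan-2-yl]-1,3-dioxan-4-one | CC[C@H](C)[C@@H]1CC(=O)O[C@H](C(C)(C)C)O1 | intermediate
9 | lithium enolate of 8 | CC[C@H](C)[C@@H]1C=C([O-])O[C@H](C(C)(C)C)O1.[Li+] | intermediate (not isolated)
10 | (2R,5RS,6R)-2-tert-butyl-6-[(2S)-butan-2-yl]-5-chloro-1,3-dioxan-4-one, C5 epimer mixture | CC[C@H](C)[C@@H]1C(Cl)C(=O)O[C@H](C(C)(C)C)O1 | intermediate
11 | ethyl (R)-3-hydroxybutanoate | C[C@@H](O)CC(=O)OCC | starting material
12 | tert-butyl acetate | CC(=O)OC(C)(C)C | starting material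
13 | lithium enolate of tert-butyl acetate | C=C([O-])OC(C)(C)C.[Li+] | intermediate (not isolated)
14 | tert-butyl (5R)-5-hydroxy-3-oxohexanoate | C[C@@H](O)CC(=O)CC(=O)OC(C)(C)C | intermediate
15 | (5R)-5-hydroxy-3-oxohexanoic acid | C[C@@H](O)CC(=O)CC(=O)O | intermediate (not isolated)
16 | (6R)-4-hydroxy-6-methyl-5,6-dihydro-2H-pyran-2-one | C[C@@H]1CC(O)=CC(=O)O1 | intermediate
17 | (R)-citronellal | O=CC[C@H](C)CCC=C(C)C | starting material
18 | dimethyl (1-diazo-2-oxopropyl)phosphonate | CC(=O)C(=[N+]=[N-])P(=O)(OC)OC | starting material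
19 | dimethyl (diazomethyl)phosphonate | COP(=O)(OC)C=[N+]=[N-] | intermediate (not isolated)
20 | (4R)-4,8-dimethylnon-7-en-1-yne | C#CC[C@H](C)CCC=C(C)C | intermediate
21 | chlorobis(cyclopentadienyl)[(1E,4R)-4,8-dimethylnona-1,7-dien-1-yl]zirconium | Cl[Zr](/C=C/C[C@H](C)CCC=C(C)C)(C1C=CC=C1)C1C=CC=C1 | intermediate (not isolated)
22 | (1E,4R)-1-iodo-4,8-dimethylnona-1,7-diene | I/C=C/C[C@H](C)CCC=C(C)C | intermediate
23 | (6R,8E)-9-iodo-2,6-dimethylnon-8-ene-2,3-diol, C3 epimers | I/C=C/C[C@H](C)CCC(O)C(C)(C)O | intermediate (not isolated)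
24 | (4R,6E)-7-iodo-4-methylhept-6-enal | I/C=C/C[C@H](C)CCC=O | intermediate
25 | (4R,6E)-7-iodo-4-methylhept-6-enoic acid | I/C=C/C[C@H](C)CCC(=O)O | intermediate
26 | (4R,6E)-7-iodo-4-methylhept-6-enoyl chloride | I/C=C/C[C@H](C)CCC(Cl)=O | intermediate (not isolated)
27 | (2R)-2-methyl-6-oxo-3,6-dihydro-2H-pyran-4-yl (4R,6E)-7-iodo-4-methylhept-6-enoate | I/C=C/C[C@H](C)CCC(=O)OC1=CC(=O)O[C@H](C)C1 | intermediate
28 | (2R,6S)-2-tert-butyl-6-[(2S)-butan-2-yl]-4-oxo-1,3-dioxan-5-yl radical | CC[C@H](C)[C@@H]1[CH]C(=O)O[C@H](C(C)(C)C)O1 | intermediate (not isolated)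
29 | (2R,5R,6R)-2-tert-butyl-6-[(2S)-butan-2-yl]-5-[(1E,4R)-4-methyl-7-{[(2R)-2-methyl-6-oxo-3,6-dihydro-2H-pyran-4-yl]oxy}-7-oxohept-1-en-1-yl]-1,3-dioxan-4-one | CC[C@H](C)[C@@H]1[C@@H](/C=C/C[C@H](C)CCC(=O)OC2=CC(=O)O[C@H](C)C2)C(=O)O[C@H](C(C)(C)C)O1 | intermediate
30 | (2R,5R,6R)-2-tert-butyl-6-[(2S)-butan-2-yl]-5-[(1E,4R)-7-[(6R)-4-hydroxy-6-methyl-2-oxo-5,6-dihydro-2H-pyran-3-yl]-4-methyl-7-oxohept-1-en-1-yl]-1,3-dioxan-4-one | CC[C@H](C)[C@@H]1[C@@H](/C=C/C[C@H](C)CCC(=O)C2=C(O)C[C@@H](C)OC2=O)C(=O)O[C@H](C(C)(C)C)O1 | intermediate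
31 | (2R,3R,4S)-3-hydroxy-2-[(1E,4R)-7-[(6R)-4-hydroxy-6-methyl-2-oxo-5,6-dihydro-2H-pyran-3-yl]-4-methyl-7-oxohept-1-en-1-yl]-4-methylhexanoic acid | CC[C@H](C)[C@@H](O)[C@@H](/C=C/C[C@H](C)CCC(=O)C1=C(O)C[C@@H](C)OC1=O)C(=O)O | target

**Summary**

Total step count: 15. Longest linear sequence: 8 steps (steps 8–15 from 17; equally steps 1–5 and 13–15 from 1).

Steps most likely to fail:

1. Step 13. Homocoupling and hydrodechlorination may outrun the cross-coupling, over-reduction of radical 28 to an enolate may trigger β-elimination that opens the template, and facial selectivity at C5 may be incomplete. The fallback makes the alkenyl partner a carbonyl-free nucleophile and finishes the side chain afterwards. It sets out from 21 (made from 20 as in step 9, not quenched with iodine) and 10: a Ni-catalysed Negishi-type coupling of the alkenylzirconocene with the α-chloro ester (NiCl2·dme, bipyridine-type ligand, DME/THF) should give the coupled diene F1. Selective epoxidation of its trisubstituted alkene (mCPBA, 0 °C) gives the epoxide F2, periodic acid cleaves this to the aldehyde F3, and Pinnick oxidation gives the acid F4. DCC/DMAP acylation of 16 with F4 (O-acylation and in-flask O→C shift, passing through 29) gives 30, where the fallback rejoins the route before step 15.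

2. Step 5. The lithium enolate 9 may fragment by β-elimination before it is chlorinated, or chlorinate twice. The fallback chlorinates the open chain before the ring is built. It sets out from 5: LDA (2.2 equiv, THF, −78 → −40 °C) gives the Fráter–Seebach dilithium dianion F5, which cannot eliminate, and hexachloroethane converts it into the chlorohydrin ester F6. The ester is cleaved without base (aq. HCl/dioxane or an esterase at pH 7, so that no glycidate forms) to the chloro acid F7, and acetalisation with 7 as in step 4 returns to the route at 10.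

3. Step 14. The acyl migration may stall, DMAP may open the dioxanone, or the C5 alkene may drift into conjugation. The fallback moves the acyl migration ahead of the fragment coupling. It sets out from 25 and 16: DCC/DMAP gives the C-acyl vinyl iodide F8 directly, and NaHMDS converts it into its sodium enolate F9, which serves as a spectator acac-type anion. F9 is coupled with 10 under the conditions of step 13 and gives 30 after acidic work-up, where the route continues with step 15.

**Further compounds**

F1 | step 13 | (2R,5R,6R)-2-tert-butyl-6-[(2S)-butan-2-yl]-5-[(1E,4R)-4,8-dimethylnona-1,7-dien-1-yl]-1,3-dioxan-4-one | CC[C@H](C)[C@@H]1[C@@H](/C=C/C[C@H](C)CCC=C(C)C)C(=O)O[C@H](C(C)(C)C)O1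
F2 | step 13 | (2R,5R,6R)-2-tert-butyl-6-[(2S)-butan-2-yl]-5-[(1E,4R)-6-(3,3-dimethyloxiran-2-yl)-4-methylhex-1-en-1-yl]-1,3-dioxan-4-one, epoxide epimers | CC[C@H](C)[C@@H]1[C@@H](/C=C/C[C@H](C)CCC2OC2(C)C)C(=O)O[C@H](C(C)(C)C)O1
F3 | step 13 | (4R,6E)-7-{(2R,5R,6R)-2-tert-butyl-6-[(2S)-butan-2-yl]-4-oxo-1,3-dioxan-5-yl}-4-methylhept-6-enal | CC[C@H](C)[C@@H]1[C@@H](/C=C/C[C@H](C)CCC=O)C(=O)O[C@H](C(C)(C)C)O1
F4 | step 13 | (4R,6E)-7-{(2R,5R,6R)-2-tert-butyl-6-[(2S)-butan-2-yl]-4-oxo-1,3-dioxan-5-yl}-4-methylhept-6-enoic acid | CC[C@H](C)[C@@H]1[C@@H](/C=C/C[C@H](C)CCC(=O)O)C(=O)O[C@H](C(C)(C)C)O1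
F5 | step 5 | dilithium alkoxide enolate of 5 | CC[C@H](C)[C@@H]([O-])C=C([O-])OCC.[Li+].[Li+]
F6 | step 5 | ethyl (3R,4S)-2-chloro-3-hydroxy-4-methylhexanoate, C2 epimers | CC[C@H](C)[C@@H](O)C(Cl)C(=O)OCC
F7 | step 5 | (3R,4S)-2-chloro-3-hydroxy-4-methylhexanoic acid, C2 epimers | CC[C@H](C)[C@@H](O)C(Cl)C(=O)O
F8 | step 14 | (6R)-4-hydroxy-3-[(4R,6E)-7-iodo-4-methylhept-6-enoyl]-6-methyl-5,6-dihydro-2H-pyran-2-one | I/C=C/C[C@H](C)CCC(=O)C1=C(O)C[C@@H](C)OC1=O
F9 | step 14 | sodium enolate of F8 | I/C=C/C[C@H](C)CCC(=O)C1=C([O-])C[C@@H](C)OC1=O.[Na+]
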